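The cyclohexane core (C1 bearing the side chain, C2–O-isovaleryl, C3=O, C4(CH3)–C5 oxirane, C6) is read as a masked 2-methylcyclohex-2-enone whose C1 holds C7 at the acid level. C1–C2 and C4=C5 are therefore cut as Michael and aldol-condensation bonds. One amine-catalysed cascade joins two acyclic partners, closes the six-membered ring and sets C1, the centre that later relays C2, C3, the ring oxirane and C7. The precursors are a 4-oxobut-2-enoic acid derivative and tert-butyl 3-oxopentanoate. C7 is carried as a Weinreb amide so that it can later be told apart from the isovalerate and become a chloromethyl ketone in one step.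

Key step: step 3

Remark: atom labels follow the target (ring C1–C6 as above; C7 side-chain oxirane carbon, C14 its CH2, C8 chain C=O, C9=C10, C11 the C–OOH carbon); compounds 1, 2, 5, 9, 15 and 16 and all reagents are assumed to be purchased.

Step 1
Reactants: 1 2,2-dimethoxyacetaldehyde (60 wt% in water); 2 N-methoxy-N-methyl-2-(triphenyl-λ5-phosphanylidene)acetamide
Product: 3 (E)-N,4,4-trimethoxy-N-methylbut-2-enamide
Conditions: CH2Cl2, 0 °C to rt
Reagents that add atoms: none
Why: Wittig olefination with a stabilised amide ylide, which should give the E-alkene while the second aldehyde of glyoxal stays masked as its dimethyl acetal.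

Step 2
Reactants: 3 (E)-N,4,4-trimethoxy-N-methylbut-2-enamide
Product: 4 (E)-N-methoxy-N-methyl-4-oxobut-2-enamide
Conditions: 1 M HCl, THF, rt
Reagents that add atoms: water, O
Why: Acid-catalysed acetal hydrolysis; the conjugated Weinreb amide tolerates dilute acid and the more stable E-geometry is kept.

Step 3
Reactants: 4 (E)-N-methoxy-N-methyl-4-oxobut-2-enamide; 5 tert-butyl 3-oxopentanoate
Product: 7 (R)-N-methoxy-N,4-dimethyl-5-oxocyclohex-3-ene-1-carboxamide, via Michael adduct 6 (not isolated)
Conditions: (S)-2-{bis[3,5-bis(trifluoromethyl)phenyl][(trimethylsilyl)oxy]methyl}pyrrolidine (10 mol%), toluene, rt; then TsOH·H2O (20 mol%), toluene, 80 °C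
Reagents that add atoms: none
Why: The pyrrolidine condenses with the aldehyde of 4 to an E-iminium ion, the enol of 5 adds to the carbon β to the iminium carbon (α to the amide, future C1) and hydrolysis releases adduct 6 with C1–C2 in place; TsOH then enolises the ethyl ketone toward its CH2 (C4), which attacks the aldehyde (C5), water is lost to give C4=C5, and the tert-butyl ester is cleaved to a β-keto acid that loses CO2 at C2. The closest known reaction type is the diarylprolinol silyl ether-catalysed Michael addition of β-keto esters to enals followed by acid-mediated aldol condensation and decarboxylation to 5-substituted cyclohex-2-enones. The ring closes by a 6-(enolendo)-exo-trig aldol addition. C1 is controlled by the catalyst: the silyloxydiarylmethyl group of the (S)-pyrrolidine covers one face of the s-trans E-iminium ion, so the nucleophile should enter from the open face and give 1R. The step needs attack at the iminium β-carbon and not conjugate addition to the amide, which the much lower LUMO of the iminium ion secures, and it needs C4 rather than C2 as the aldol donor, which ring size secures because closure from C2 would give a four-membered ring.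

Step 4
Reactants: 7 (R)-N-methoxy-N,4-dimethyl-5-oxocyclohex-3-ene-1-carboxamide
Product: 8 (1R,6S)-6-hydroxy-N-methoxy-N,4-dimethyl-5-oxocyclohex-3-ene-1-carboxamide
Conditions: KN(SiMe3)2, THF, −78 °C; then (±)-3-phenyl-2-(phenylsulfonyl)oxaziridine, −78 °C; AcOH quench
Reagents that add atoms: 3-phenyl-2-(phenylsulfonyl)oxaziridine, O=S(=O)(c1ccccc1)N1OC1c1ccccc1
Why: Kinetic deprotonation at C2 gives the cross-conjugated potassium dienolate, and oxygen transfer from the N-sulfonyloxaziridine (enolate α-hydroxylation) should occur on the face opposite the adjacent C1 carboxamide, setting the trans C2 carbinol (6S in the name), which is also the more stable diequatorial epimer.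

Step 5
Reactants: 8 (1R,6S)-6-hydroxy-N-methoxy-N,4-dimethyl-5-oxocyclohex-3-ene-1-carboxamide; 9 3-methylbutanoyl chloride (isovaleryl chloride)
Product: 10 (1S,6R)-6-[methoxy(methyl)carbamoyl]-3-methyl-2-oxocyclohex-3-en-1-yl 3-methylbutanoate
Conditions: pyridine, 4-(dimethylamino)pyridine (cat.), CH2Cl2, 0 °C
Reagents that add atoms: none
Why: Nucleophile-catalysed O-acylation of the secondary ketol by the acid chloride; no stereocentre is touched and the poorly acidic C1–H of the amide disfavours β-elimination of the new ester.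

Step 6
Reactants: 10 (1S,6R)-6-[methoxy(methyl)carbamoyl]-3-methyl-2-oxocyclohex-3-en-1-yl 3-methylbutanoate
Product: 11 (1S,2S,6R)-2-hydroxy-6-[methoxy(methyl)carbamoyl]-3-methylcyclohex-3-en-1-yl 3-methylbutanoate
Conditions: NaBH4, CeCl3·7H2O, MeOH, −78 °C
Reagents that add atoms: none
Why: Luche 1,2-reduction: axial hydride delivery to the half-chair with the C1 and C2 substituents equatorial should give the equatorial C3 alcohol, cis to the C1 amide and trans to the C2 ester (2S in the name), while ester and Weinreb amide are inert to NaBH4 at this temperature.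

Step 7
Reactants: 11 (1S,2S,6R)-2-hydroxy-6-[methoxy(methyl)carbamoyl]-3-methylcyclohex-3-en-1-yl 3-methylbutanoate
Product: 12 (1R,2R,3S,4R,6S)-2-hydroxy-4-[methoxy(methyl)carbamoyl]-1-methyl-7-oxabicyclo[4.1.0]heptan-3-yl 3-methylbutanoate
Conditions: VO(acac)2 (cat.), t-BuOOH, CH2Cl2, 0 °C to rt
Reagents that add atoms: tert-butyl hydroperoxide, CC(C)(C)OO
Why: Hydroxyl-directed epoxidation of a cyclic allylic alcohol: the vanadium-bound peroxide delivers oxygen to the alkene face syn to the C3 hydroxyl, which is the face of the C1 substituent, and so sets the C4 and C5 oxirane centres.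

Step 8
Reactants: 12 (1R,2R,3S,4R,6S)-2-hydroxy-4-[methoxy(methyl)carbamoyl]-1-methyl-7-oxabicyclo[4.1.0]heptan-3-yl 3-methylbutanoate
Product: 13 (1S,2R,3S,4R,6S)-4-[methoxy(methyl)carbamoyl]-1-methyl-2-[(triethylsilyl)oxy]-7-oxabicyclo[4.1.0]heptan-3-yl 3-methylbutanoate
Conditions: Et3SiCl, imidazole, 4-(dimethylamino)pyridine (cat.), DMF, rt
Reagents that add atoms: chlorotriethylsilane, CC[Si](Cl)(CC)CC
Why: Silylation of the secondary alcohol keeps C3 at the alcohol level and unreactive while carbon nucleophiles are used at C7; no stereocentre changes (the descriptor at C1 of the name changes only through ligand priorities).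

Step 9
Reactants: 13 (1S,2R,3S,4R,6S)-4-[methoxy(methyl)carbamoyl]-1-methyl-2-[(triethylsilyl)oxy]-7-oxabicyclo[4.1.0]heptan-3-yl 3-methylbutanoate
Product: 14 (1S,2R,3S,4R,6S)-4-(chloroacetyl)-1-methyl-2-[(triethylsilyl)oxy]-7-oxabicyclo[4.1.0]heptan-3-yl 3-methylbutanoate
Conditions: ICH2Cl, MeLi·LiBr, THF–Et2O, −78 °C; AcOH quench at −78 °C
Reagents that add atoms: chloroiodomethane, ClCI
Why: Homologation of a Weinreb amide with a lithium carbenoid: chloromethyllithium, formed by iodine–lithium exchange in the presence of 13, adds once and the chelated tetrahedral adduct survives until the cold acidic quench, while the hindered secondary isovalerate should react much more slowly.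

Step 10
Reactants: 15 1,3-dithiane; 16 1-bromo-3-methylbut-2-ene (prenyl bromide)
Product: 17 2-(3-methylbut-2-en-1-yl)-1,3-dithiane
Conditions: n-BuLi, THF, −30 °C; then 16, −78 to 0 °C
Reagents that add atoms: none
Why: Corey–Seebach alkylation: 2-lithio-1,3-dithiane displaces bromide at the primary allylic carbon (SN2), giving the linear prenyl dithiane that carries C8–C13.

Step 11
Reactants: 14 (1S,2R,3S,4R,6S)-4-(chloroacetyl)-1-methyl-2-[(triethylsilyl)oxy]-7-oxabicyclo[4.1.0]heptan-3-yl 3-methylbutanoate; 17 2-(3-methylbut-2-en-1-yl)-1,3-dithiane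
Product: 20 (1S,2R,3S,4R,6S)-1-methyl-4-{(2R)-2-[2-(3-methylbut-2-en-1-yl)-1,3-dithian-2-yl]oxiran-2-yl}-2-[(triethylsilyl)oxy]-7-oxabicyclo[4.1.0]heptan-3-yl 3-methylbutanoate, via lithiated dithiane 18 (not isolated), via chlorohydrin lithium alkoxide 19 (not isolated)
Conditions: 17, n-BuLi, THF, −25 °C; then 14, THF, −78 °C; warm to 0 °C
Reagents that add atoms: none
Why: Corey–Seebach acyl-anion addition to the α-chloro ketone and 3-exo-tet closure of the chlorohydrin alkoxide with the carbonyl oxygen retained; under Felkin–Anh control (oxygen-bearing C2 anti to the nucleophile, C1–H on the side of the CH2Cl group, C6 next to the carbonyl oxygen) the dithiane should enter on the face that makes C7 R.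

Step 12
Reactants: 20 (1S,2R,3S,4R,6S)-1-methyl-4-{(2R)-2-[2-(3-methylbut-2-en-1-yl)-1,3-dithian-2-yl]oxiran-2-yl}-2-[(triethylsilyl)oxy]-7-oxabicyclo[4.1.0]heptan-3-yl 3-methylbutanoate
Product: 21 (1R,2R,3S,4R,6S)-2-hydroxy-1-methyl-4-{(2R)-2-[2-(3-methylbut-2-en-1-yl)-1,3-dithian-2-yl]oxiran-2-yl}-7-oxabicyclo[4.1.0]heptan-3-yl 3-methylbutanoate
Conditions: Bu4NF, AcOH (1:1), THF, 0 °C
Reagents that add atoms: none
Why: Fluoride cleavage of the triethylsilyl ether buffered with acetic acid, so that no alkoxide forms next to the isovalerate and the epoxides and the dithiane stay untouched.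

Step 13
Reactants: 21 (1R,2R,3S,4R,6S)-2-hydroxy-1-methyl-4-{(2R)-2-[2-(3-methylbut-2-en-1-yl)-1,3-dithian-2-yl]oxiran-2-yl}-7-oxabicyclo[4.1.0]heptan-3-yl 3-methylbutanoate
Product: 22 (1S,3S,4R,6S)-1-methyl-4-[(2R)-2-(4-methylpent-3-enoyl)oxiran-2-yl]-2-oxo-7-oxabicyclo[4.1.0]heptan-3-yl 3-methylbutanoate
Conditions: Dess–Martin periodinane (excess), MeCN–CH2Cl2–H2O (8:1:1), rt
Reagents that add atoms: water, O
Why: Dess–Martin periodinane oxidises the C3 alcohol to the ketone and, in wet acetonitrile, also cleaves the 1,3-dithiane by sulfur activation and hydrolysis (oxidative dethioacetalisation), so both carbonyl groups appear in one non-basic operation that keeps the β,γ-alkene out of conjugation and puts no stereocentre at risk.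

Step 14
Reactants: 22 (1S,3S,4R,6S)-1-methyl-4-[(2R)-2-(4-methylpent-3-enoyl)oxiran-2-yl]-2-oxo-7-oxabicyclo[4.1.0]heptan-3-yl 3-methylbutanoate
Product: 23 (1S,3S,4R,6S)-4-{(2R)-2-[(2E)-4-hydroperoxy-4-methylpent-2-enoyl]oxiran-2-yl}-1-methyl-2-oxo-7-oxabicyclo[4.1.0]heptan-3-yl 3-methylbutanoate
Conditions: O2, 5,10,15,20-tetraphenylporphyrin (cat.), visible light, CH2Cl2, −20 °C
Reagents that add atoms: dioxygen, O=O
Why: Schenck ene reaction: singlet oxygen adds to the trisubstituted alkene with abstraction of a C9 hydrogen, which is allylic and activated by the C8 carbonyl, so that the O–O group ends on tertiary C11 and the alkene shifts to the conjugated E C9=C10 position, the regiochemistry that allylic carbonyl groups are known to favour.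

Compound list
1 | 2,2-dimethoxyacetaldehyde | COC(OC)C=O | starting material
2 | N-methoxy-N-methyl-2-(triphenyl-λ5-phosphanylidene)acetamide | CON(C)C(=O)C=P(c1ccccc1)(c1ccccc1)c1ccccc1 | starting material
3 | (E)-N,4,4-trimethoxy-N-methylbut-2-enamide | CON(C)C(=O)/C=C/C(OC)OC | intermediate
4 | (E)-N-methoxy-N-methyl-4-oxobut-2-enamide | CON(C)C(=O)/C=C/C=O | intermediate
5 | tert-butyl 3-oxopentanoate | CCC(=O)CC(=O)OC(C)(C)C | starting material
6 | tert-butyl (3R)-3-[methoxy(methyl)carbamoyl]-5-oxo-2-propanoylpentanoate (both C2 epimers) | CCC(=O)C(C(=O)OC(C)(C)C)[C@@H](CC=O)C(=O)N(C)OC | intermediate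
7 | (R)-N-methoxy-N,4-dimethyl-5-oxocyclohex-3-ene-1-carboxamide | CON(C)C(=O)[C@@H]1CC=C(C)C(=O)C1 | intermediate
8 | (1R,6S)-6-hydroxy-N-methoxy-N,4-dimethyl-5-oxocyclohex-3-ene-1-carboxamide | O[C@@H]1C(=O)C(C)=CC[C@H]1C(=O)N(C)OC | intermediate
9 | 3-methylbutanoyl chloride | CC(C)CC(Cl)=O | starting material
10 | (1S,6R)-6-[methoxy(methyl)carbamoyl]-3-methyl-2-oxocyclohex-3-en-1-yl 3-methylbutanoate | CC(C)CC(=O)O[C@@H]1C(=O)C(C)=CC[C@H]1C(=O)N(C)OC | intermediate
11 | (1S,2S,6R)-2-hydroxy-6-[methoxy(methyl)carbamoyl]-3-methylcyclohex-3-en-1-yl 3-methylbutanoate | CC(C)CC(=O)O[C@@H]1[C@@H](O)C(C)=CC[C@H]1C(=O)N(C)OC | intermediate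
12 | (1R,2R,3S,4R,6S)-2-hydroxy-4-[methoxy(methyl)carbamoyl]-1-methyl-7-oxabicyclo[4.1.0]heptan-3-yl 3-methylbutanoate | CC(C)CC(=O)O[C@@H]1[C@@H](O)[C@@]2(C)O[C@H]2C[C@H]1C(=O)N(C)OC | intermediate
13 | (1S,2R,3S,4R,6S)-4-[methoxy(methyl)carbamoyl]-1-methyl-2-[(triethylsilyl)oxy]-7-oxabicyclo[4.1.0]heptan-3-yl 3-methylbutanoate | CC(C)CC(=O)O[C@@H]1[C@@H](O[Si](CC)(CC)CC)[C@@]2(C)O[C@H]2C[C@H]1C(=O)N(C)OC | intermediate
14 | (1S,2R,3S,4R,6S)-4-(chloroacetyl)-1-methyl-2-[(triethylsilyl)oxy]-7-oxabicyclo[4.1.0]heptan-3-yl 3-methylbutanoate | CC(C)CC(=O)O[C@@H]1[C@@H](O[Si](CC)(CC)CC)[C@@]2(C)O[C@H]2C[C@H]1C(=O)CCl | intermediate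
15 | 1,3-dithiane | C1CSCSC1 | starting material
16 | 1-bromo-3-methylbut-2-ene | CC(C)=CCBr | starting material
17 | 2-(3-methylbut-2-en-1-yl)-1,3-dithiane | CC(C)=CCC1SCCCS1 | intermediate
18 | 2-lithio-2-(3-methylbut-2-en-1-yl)-1,3-dithiane | [Li]C1(CC=C(C)C)SCCCS1 | intermediate
19 | lithium alkoxide of the C7 chlorohydrin from 14 and 18 (C7 bears O−, CH2Cl and the 2-prenyl-1,3-dithian-2-yl group; ring as in 14) | CC(C)CC(=O)O[C@@H]1[C@@H](O[Si](CC)(CC)CC)[C@@]2(C)O[C@H]2C[C@H]1[C@@]([O-])(CCl)C1(CC=C(C)C)SCCCS1.[Li+] | intermediate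
20 | (1S,2R,3S,4R,6S)-1-methyl-4-{(2R)-2-[2-(3-methylbut-2-en-1-yl)-1,3-dithian-2-yl]oxiran-2-yl}-2-[(triethylsilyl)oxy]-7-oxabicyclo[4.1.0]heptan-3-yl 3-methylbutanoate | CC(C)CC(=O)O[C@@H]1[C@@H](O[Si](CC)(CC)CC)[C@@]2(C)O[C@H]2C[C@H]1[C@]1(C2(CC=C(C)C)SCCCS2)CO1 | intermediate
21 | (1R,2R,3S,4R,6S)-2-hydroxy-1-methyl-4-{(2R)-2-[2-(3-methylbut-2-en-1-yl)-1,3-dithian-2-yl]oxiran-2-yl}-7-oxabicyclo[4.1.0]heptan-3-yl 3-methylbutanoate | CC(C)CC(=O)O[C@@H]1[C@@H](O)[C@@]2(C)O[C@H]2C[C@H]1[C@]1(C2(CC=C(C)C)SCCCS2)CO1 | intermediate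
22 | (1S,3S,4R,6S)-1-methyl-4-[(2R)-2-(4-methylpent-3-enoyl)oxiran-2-yl]-2-oxo-7-oxabicyclo[4.1.0]heptan-3-yl 3-methylbutanoate | CC(C)CC(=O)O[C@@H]1C(=O)[C@@]2(C)O[C@H]2C[C@H]1[C@]1(C(=O)CC=C(C)C)CO1 | intermediate
23 | (1S,3S,4R,6S)-4-{(2R)-2-[(2E)-4-hydroperoxy-4-methylpent-2-enoyl]oxiran-2-yl}-1-methyl-2-oxo-7-oxabicyclo[4.1.0]heptan-3-yl 3-methylbutanoate | CC(C)CC(=O)O[C@@H]1C(=O)[C@@]2(C)O[C@H]2C[C@H]1[C@]1(C(=O)/C=C/C(C)(C)OO)CO1 | target

Total step count: 14. Longest linear sequence: 13 (steps 1–9 and 11–14; step 10 is a one-step branch).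

Steps most likely to fail

Step 11. The facial choice at the C7 carbonyl rests only on the difference between C2 and C6 as the anti substituent and may be poor or reversed. The basic carbanion may also enolise the chloromethyl ketone or expel the C2 isovalerate by β-elimination. The fallback sets out from 13 and 18 and returns at 20, attaching the two carbon substituents of C7 in the reverse order. Lithiated dithiane 18 acylates Weinreb amide 13 (THF, −78 °C) to the acyl dithiane (1S,2R,3S,4R,6S)-1-methyl-4-{[2-(3-methylbut-2-en-1-yl)-1,3-dithian-2-yl]carbonyl}-2-[(triethylsilyl)oxy]-7-oxabicyclo[4.1.0]heptan-3-yl 3-methylbutanoate F1. Chloromethyllithium (ICH2Cl, MeLi·LiBr, THF, −78 °C to rt) then adds to the C7 ketone of F1, and the chlorohydrin alkoxide 19 closes to 20. Because the incoming carbon is now C14 instead of C8 while the face preference of the substrate is unchanged, this order gives the C7 configuration opposite to that of step 11. It is the remedy if step 11 favours the 7S epimer, and it avoids pairing a basic carbanion with an enolisable β-acyloxy ketone; whichever order delivers 7R is carried on.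

Step 14. Hydrogen abstraction from the C11 methyl groups may compete with abstraction at C9, giving the secondary hydroperoxide with a terminal alkene. The fallback sets out from 22 and returns at 23, building the hydroperoxide by ionic addition and elimination. N-Bromosuccinimide and anhydrous ethereal H2O2 (Et2O, −40 °C) open the bromonium ion of the trisubstituted alkene at the tertiary carbon to give (1S,3S,4R,6S)-4-[(2R)-2-(3-bromo-4-hydroperoxy-4-methylpentanoyl)oxiran-2-yl]-1-methyl-2-oxo-7-oxabicyclo[4.1.0]heptan-3-yl 3-methylbutanoate F2, as both epimers at the CHBr carbon. Et3N (CH2Cl2, −20 °C) then removes HBr across C9–C10 by an E1cB path, since the C9 hydrogens are α to C8=O, giving the E-enone 23.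

Step 3. The amide-bearing enal is a new partner for the cascade, so slow iminium turnover, enal oligomerisation or eroded enantioselectivity are possible. The fallback sets out from 5 and returns at 7, running the cascade on the ester-bearing enal, for which this reactivity is established, and introducing the amide afterwards. Purchased ethyl (E)-4-oxobut-2-enoate F3 and 5 react under the conditions of step 3 through the adduct 4-tert-butyl 1-ethyl (2R)-2-(2-oxoethyl)-3-propanoylbutanedioate F4 (not isolated) to ethyl (R)-4-methyl-5-oxocyclohex-3-ene-1-carboxylate F5. Hydrolysis (LiOH, THF–H2O, 0 °C) gives (R)-4-methyl-5-oxocyclohex-3-ene-1-carboxylic acid F6. Coupling with N,O-dimethylhydroxylamine hydrochloride (N-ethyl-N′-(3-dimethylaminopropyl)carbodiimide hydrochloride, 1-hydroxybenzotriazole, N-methylmorpholine, CH2Cl2) then gives 7.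

Further compounds
F1 | step 11 | (1S,2R,3S,4R,6S)-1-methyl-4-{[2-(3-methylbut-2-en-1-yl)-1,3-dithian-2-yl]carbonyl}-2-[(triethylsilyl)oxy]-7-oxabicyclo[4.1.0]heptan-3-yl 3-methylbutanoate | CC(C)CC(=O)O[C@@H]1[C@@H](O[Si](CC)(CC)CC)[C@@]2(C)O[C@H]2C[C@H]1C(=O)C1(CC=C(C)C)SCCCS1
F2 | step 14 | (1S,3S,4R,6S)-4-[(2R)-2-(3-bromo-4-hydroperoxy-4-methylpentanoyl)oxiran-2-yl]-1-methyl-2-oxo-7-oxabicyclo[4.1.0]heptan-3-yl 3-methylbutanoate (both CHBr epimers) | CC(C)CC(=O)O[C@@H]1C(=O)[C@@]2(C)O[C@H]2C[C@H]1[C@]1(C(=O)CC(Br)C(C)(C)OO)CO1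
F3 | step 3 | ethyl (E)-4-oxobut-2-enoate | CCOC(=O)/C=C/C=O
F4 | step 3 | 4-tert-butyl 1-ethyl (2R)-2-(2-oxoethyl)-3-propanoylbutanedioate (both C3 epimers) | CCC(=O)C(C(=O)OC(C)(C)C)[C@@H](CC=O)C(=O)OCC
F5 | step 3 | ethyl (R)-4-methyl-5-oxocyclohex-3-ene-1-carboxylate | CCOC(=O)[C@@H]1CC=C(C)C(=O)C1
F6 | step 3 | (R)-4-methyl-5-oxocyclohex-3-ene-1-carboxylic acid | OC(=O)[C@@H]1CC=C(C)C(=O)C1
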